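## Structural features

The target is a trans-fused hydroazulenone: a cycloheptanone (C2, C3, C4, C5, C6, C10, C11) shares the C5–C6 bond with a cyclopentane (C5 to C9), and the quaternary C11 carries a methyl group and a two-carbon arm (C12, C13) that ends at C4 of a furan-2(5H)-one. In what follows the α face is the face of the C2 and C11 methyl groups and the β face that of the C11 arm; the C5 and C8 hydroxyls are α and the C6 hydrogen is β (2R,5S,6S,8R,11S in this numbering). The stereocentres form two adjacent pairs, C2/C11 and C5/C6, and C8 is held in a 1,3-relation to C5 across the gem-dimethyl carbon C9. Fragile groups are the β-hydroxy ketone C5(OH)–C6–C10(=O), which can epimerise at C6, dehydrate or undergo retro-aldol cleavage in base, and the butenolide, which tolerates neither strong base nor hydride nor hydrogenation. The real difficulty lies in the hindered tertiary carbinol C5 between C9 and the ring fusion, in its cis relation to the C8 carbinol, and in the quaternary C11 next to the C2 methine. The key step uses the fact that C5 and C8 become the termini of a diene C5=C6–C7=C8 once the five-membered ring is drawn as a 5,5-dimethylcyclopentadiene: one molecule of oxygen can then bring in both carbinol oxygens on one face, and C9, having no hydrogen, keeps the diene in place. The C6=C7 double bond that remains is α,β to the future C10 ketone, so C6 can be set afterwards.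

## Logic of the disconnections

**27 back to 23 and 24 (through 26 and 25).** The C13–C(sp2) bond to the butenolide and the O–Si bond at C8 are cut. The butenolide cannot ride through enolate chemistry, hydride or hydrogenation, so it is attached last. This leaves a primary iodide on a complete bicyclic core. The forward coupling must tolerate a ketone and a free tertiary hydroxyl, and the last desilylation must be acidic and mild.

**23 back to 21 (through 22).** No C–C bond is cut; the C13–I bond, the C6–H and C7–H bonds and the benzyl C–O bond are traced back. One hydrogenation sets C6 and frees the C13 hydroxyl. The forward step must add hydrogen to the β face of C6=C7 and must not hydrogenolyse the allylic C–O bonds.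

**21 back to 18 (through 20 and 19).** The C10 carbonyl is traced to a silyl-protected carbinol and the C8 silyl ether to the free diol. The C10 ketone cannot be present earlier because the C10 silyloxy group is the face-directing element of the key step. The forward steps need clean discrimination of C8–OH from C5–OH and of the two silyl groups.

**18 back to 16 (through 17).** The C5–O and C8–O bonds are cut together. This removes two stereocentres and the hindered tertiary carbinol in one move and leaves a flat diene. The forward step needs facial selectivity and a peroxide that is reduced before it can rearrange.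

**16 back to 14 (through 15).** The C6–C10 bond is cut, opening the seven-membered ring to a dienyl triflate and an aldehyde that cannot enolise. The forward ring closure must set C10 with the oxygen on the β face.

**14 back to 10 and 11 (through 13 and 12).** The C4–C5 bond and the C6–O triflate bond are cut, and the aldehyde is traced to a nitrile. This splits the molecule into a commercial enone and an acyclic iodide that holds C2 and C11. The forward alkylation must occur at the only enolisable position of 11, next to the quaternary carbon.

**10 back to 7 (through 9 and 8).** The chain is re-closed to a lactone (C4–O–C10). The ring is the template for C11 and keeps C10 and C4 differentiated by oxidation level. The forward opening must give the nitrile at C10 and the iodide at C4 without a diol intermediate.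

**7 back to 4 and 6, 4 back to 3 and 1, 6 back to 5.** The C11–C12 and C11–CH3 bonds are cut. The C2 methyl of a six-membered lactone enolate directs the second alkylation, so the arm must enter last. The forward step needs an electrophile reactive enough for a tetrasubstituted enolate.

## Other disconnections considered

**Alternative 1:** The cut is C6–C10 together with a temporary C5–C10 bond. The ketone carbon is tied to both ring-fusion carbons in the cyclopropanol A1. A1 would arise from the ester A2 (C10 methyl ester on C11, trisubstituted cyclopentene C5=C6 at the end of the C2–C3–C4 tether) by an intramolecular Kulinkovich reaction with Ti(OiPr)4 and cyclohexylmagnesium chloride, the titanacyclopropane being passed to the tethered alkene by ligand exchange. Oxidative cleavage of the C5–C10 bond of A1 would then open the six-membered ring to the cycloheptanone and leave oxygen on C5.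
- In its favour: two C–C bonds and the C10 oxidation level come from a plain ester in one step. C10 needs no protecting group and no alcohol–ketone shuttle. C6 is fixed cis to the C5–C10 bond by the cyclopropane, so the trans fusion follows if oxygen replaces C10 at C5 with retention. On redox economy and on the kinetic setting of C6 this plan is the better one.
- Against it here: ligand-exchange cyclopropanation is dependable for terminal and some 1,2-disubstituted alkenes, whereas C5=C6 is trisubstituted and next to C9. The free C8 hydroxyl consumes Grignard reagent. The alkene face must be chosen by remote groups. The ring opening passes through a β-keto radical at C5, whose capture by oxygen is not bound to retention.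
- Comparison: the chosen plan makes both C–O bonds in one concerted, stereospecific event on a very reactive diene, at the price of carrying C10 as a silyl ether and of three later steps to reach the ketone. The step counts are about equal; the key bond formation from A2 to A1 is the less secure.

**Alternative 2:** The cuts are C7–C8 and C5–C6. The precursor A4 is a cyclohexane (C2, C3, C4, C5, C10, C11) whose C10 carries a vinyl group (C6=C7) and a silyloxy group, and whose C5 carries a silyloxy group and the chain C9(Me2)–C8H(OBn)2. SnCl4 would ionise the acetal, C7 would attack the oxocarbenium ion (Prins cyclisation), and the C5–C10 ring bond would shift to C6 (pinacol shift). This contracts the new six-membered ring to the cyclopentane and expands the cyclohexane to the cycloheptanone A3.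
- In its favour: two C–C bonds, both rings, the C10 ketone and the C6 and C8 stereocentres arise in one step, and the cyclohexane could come from a 3-methylcyclohexanone of the pulegone family. In bond-forming economy and in having the ketone without redox steps it is better than the chosen plan, and it uses no peroxide.
- Against it here: A4 needs three contiguous fully substituted carbons (C5, C10, C11) with control of the C5/C10 configuration, which moves the difficulty into the precursor. The oxocarbenium carbon C8 is neopentyl. The migrating C5 bears a silyloxy group whose lone pair can divert the cation. This reaction class normally gives cis-fused bicycles from the diastereomer with vinyl trans to the side chain, so the trans-fused A3 needs the cis diastereomer A4 reacting through the chair with C4 axial, or else an epimerisation at C6.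
- Comparison: C5 is set early and independently of C8, whereas the cycloaddition couples the two by mechanism. Counting the steps to A4, the route is expected to be no shorter.

**Alternative 3:** The cut is C6–C10 alone. The aldehyde A6 (C10 formyl group on C11; cyclopentenol with tertiary C5 hydroxyl, C6=C7 and silylated C8 hydroxyl at the end of the tether) would be closed to A5 by intramolecular hydroacylation with [Rh(nbd)(dppe)]BF4 after hydrogenation of the diene ligand. Rhodium inserts into the aldehyde C–H bond, the C5 hydroxyl holds the metal on the α face, and hydride and acyl add across C6=C7.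
- In its favour: the step is atom-economical and redox-neutral, gives the C10 ketone directly, and sets C6 kinetically with the acyl group cis to the directing hydroxyl, which is the target's relation. On the control of C6 and on the number of steps after ring closure it is better than the chosen plan, and equal to it in convergence.
- Against it here: hydroacylation closes five-membered rings readily and seven-membered rings only with special assistance. Decarbonylation competes when insertion is slow. The alkene is flanked by the quaternary C5. The regiochemistry (C6 against C7) is not assured. The acyl group must reach the α face of C6 while its tether leaves C5 from the β face, a strained arrangement for a syn addition.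
- Comparison: the C5 and C8 carbinols of A6 must be made beforehand in separate operations, whereas the chosen plan sets them together. The ring closure of the chosen plan, an organochromium addition to an aldehyde, is the more dependable.

Key step: step 13

**Remarks on the chemistry**
- Chiral pool: (R)-pulegone has the right configuration for C2 but would need a ring cleavage with loss of one carbon to give the C10–C4 chain. Methyl hydrogen (R)-3-methylglutarate (1) maps onto C10–C11–C2–C3–C4 atom for atom and is assumed to be purchasable, like 5, 11 and 24.
- Key-step pair: the diene and its endoperoxide were checked centre by centre against the target (C2 R, C11 S, peroxide oxygens α, C10 silyloxy β). No configuration needed changing.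
- Precursor design: the C13 oxygen is carried as a benzyl ether instead of a silyl ether, so that one hydrogenation both sets C6 and frees C13–OH. C10 is carried as a nitrile instead of an acetal, which avoids a diol differentiation and saves a step.

## Route

Step 1
Reactants: 1 methyl hydrogen (R)-3-methylglutarate
Product: 3 (R)-4-methyltetrahydro-2H-pyran-2-one, via hydroxy ester 2 (not isolated)
Conditions: BH3·SMe2, THF, 0 °C → rt; MeOH quench; TsOH (cat.), CH2Cl2, rt
Reagents that add atoms: none
Why: Borane reduces the carboxylic acid much faster than the ester (chemoselective acid reduction), and the δ-hydroxy ester lactonises under acid; the C2 stereocentre is not touched.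

Step 2
Reactants: 3 (R)-4-methyltetrahydro-2H-pyran-2-one
Product: 4 (3S,4R)-3,4-dimethyltetrahydro-2H-pyran-2-one
Conditions: LiN(iPr)2, THF, −78 °C; MeI, −78 °C
Reagents that add atoms: iodomethane, CI
Why: Lactone enolate alkylation; the electrophile enters anti to the C2 methyl and gives the trans lactone. This centre is re-enolised in step 4, so its purity is not critical.

Step 3
Reactants: 5 2-(benzyloxy)ethanol
Product: 6 2-(benzyloxy)ethyl trifluoromethanesulfonate
Conditions: Tf2O, pyridine, CH2Cl2, −78 → 0 °C; used at once
Reagents that add atoms: trifluoromethanesulfonic anhydride, O=S(=O)(OS(=O)(=O)C(F)(F)F)C(F)(F)F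
Why: O-Sulfonylation of a primary alcohol; a triflate is chosen because β-alkoxy halides are too sluggish for a tetrasubstituted enolate.

Step 4
Reactants: 4 (3S,4R)-3,4-dimethyltetrahydro-2H-pyran-2-one; 6 2-(benzyloxy)ethyl trifluoromethanesulfonate
Product: 7 (3S,4R)-3-[2-(benzyloxy)ethyl]-3,4-dimethyltetrahydro-2H-pyran-2-one (the two methyl groups cis)
Conditions: LiN(iPr)2, THF, −78 °C; 6, −78 → −40 °C
Reagents that add atoms: none
Why: Alkylation of the tetrasubstituted lactone enolate forms the quaternary C11. Allylic strain with the enolate methyl should push the C2 methyl pseudo-axial, and the triflate then attacks the opposite face, which places the arm trans to the C2 methyl (C11 S).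

Step 5
Reactants: 7 (3S,4R)-3-[2-(benzyloxy)ethyl]-3,4-dimethyltetrahydro-2H-pyran-2-one
Product: 8 (3S,4R)-3-[2-(benzyloxy)ethyl]-3,4-dimethyltetrahydro-2H-pyran-2-ol (lactol, both anomers)
Conditions: iBu2AlH (1.1 equiv), CH2Cl2, −78 °C; aq. potassium sodium tartrate
Reagents that add atoms: none
Why: Partial reduction of a δ-lactone to the lactol; the tetrahedral aluminium intermediate is stable at −78 °C, and the hindered carbonyl carbon helps against over-reduction.

Step 6
Reactants: 8 lactol
Product: 9 (E)-oxime of (2S,3R)-2-[2-(benzyloxy)ethyl]-5-hydroxy-2,3-dimethylpentanal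
Conditions: NH2OH·HCl, pyridine, EtOH, rt
Reagents that add atoms: hydroxylamine hydrochloride, Cl.NO
Why: Oxime formation drains the lactol through its open hydroxy aldehyde form; this frees the C4 hydroxyl and marks C10 as nitrogen-bearing in one operation.

Step 7
Reactants: 9 hydroxy oxime
Product: 10 (2S,3R)-2-[2-(benzyloxy)ethyl]-5-iodo-2,3-dimethylpentanenitrile
Conditions: PPh3 (2.5 equiv), I2 (2.5 equiv), imidazole (6 equiv), CH2Cl2, 0 °C → rt
Reagents that add atoms: iodine, II
Why: Triphenylphosphine–iodine activates both hydroxyl groups: iodide displaces the primary alkoxyphosphonium (Appel reaction), and the O-phosphonium aldoxime loses triphenylphosphine oxide to give the nitrile (aldoxime dehydration). C11 has no α-hydrogen, so nothing can epimerise.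

Step 8
Reactants: 10 iodo nitrile; 11 4,4-dimethylcyclopent-2-en-1-one
Product: 12 (2S,3R)-2-[2-(benzyloxy)ethyl]-5-(5,5-dimethyl-2-oxocyclopent-3-en-1-yl)-2,3-dimethylpentanenitrile (both epimers at the ring carbon)
Conditions: 11 (2 equiv), LiN(iPr)2, THF, −78 °C; then 10, DMPU, −78 → −20 °C
Reagents that add atoms: none
Why: Kinetic deprotonation of the enone can only occur at C5, because the γ-carbon is quaternary, and the cross-conjugated enolate is alkylated by the unbranched primary iodide (SN2). The new ring stereocentre is erased in step 9, and the hindered β-carbon of 11 suppresses self-addition.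

Step 9
Reactants: 12 alkylated enone
Product: 13 2-[(3R,4S)-6-(benzyloxy)-4-cyano-3,4-dimethylhexyl]-3,3-dimethylcyclopenta-1,4-dien-1-yl trifluoromethanesulfonate
Conditions: KN(SiMe3)2, THF, −78 °C; PhNTf2, −78 → 0 °C
Reagents that add atoms: N-phenylbis(trifluoromethanesulfonimide), O=S(=O)(N(c1ccccc1)S(=O)(=O)C(F)(F)F)C(F)(F)F
Why: Enol triflate formation; the single remaining α-hydrogen is removed and the dienolate is trapped on oxygen, which gives the diene C5=C6–C7=C8 with the leaving group on C6. The nitrile has no α-hydrogen.

Step 10
Reactants: 13 dienyl triflate nitrile
Product: 14 2-[(3R,4S)-6-(benzyloxy)-4-formyl-3,4-dimethylhexyl]-3,3-dimethylcyclopenta-1,4-dien-1-yl trifluoromethanesulfonate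
Conditions: iBu2AlH, toluene, −78 °C; aq. tartaric acid (pH 4), 0 °C
Reagents that add atoms: water, O
Why: Single hydride addition to the hindered nitrile gives an N-aluminio aldimine that is hydrolysed on work-up (nitrile-to-aldehyde reduction). Enol triflate and benzyl ether are inert at −78 °C, and the aldehyde cannot enolise.

Step 11
Reactants: 14 dienyl triflate aldehyde
Product: 15 (4S,5S,6R)-5-[2-(benzyloxy)ethyl]-1,1,5,6-tetramethyl-1,4,5,6,7,8-hexahydroazulen-4-ol (C10–OH β, cis to the C11 arm)
Conditions: CrCl2 (8 equiv), NiCl2 (2 mol % of Cr), degassed DMF, rt, 0.005 M, slow addition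
Reagents that add atoms: none
Why: Nozaki–Hiyama–Kishi reaction: zerovalent nickel formed in situ inserts into the C6–O bond, transmetalation to trivalent chromium gives a dienylchromium species, and this adds to the aldehyde in a 7-exo-trig closure under high dilution. A Felkin–Anh arrangement with the C12 arm anti to the incoming C6 and the C11 methyl beside the trajectory should place the new hydroxyl on the β face.

Step 12
Reactants: 15 dienol
Product: 16 triethylsilyl ether of 15 (bicyclic 5,5-dimethylcyclopentadiene; C10–OSiEt3 β, benzyl ether on C13)
Conditions: Et3SiOTf, 2,6-lutidine, CH2Cl2, −78 °C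
Reagents that add atoms: triethylsilyl trifluoromethanesulfonate, CC[Si](CC)(CC)OS(=O)(=O)C(F)(F)F
Why: Silylation of a hindered secondary alcohol with the silyl triflate under buffered, cold conditions, which keep the dienylic carbinol from ionising. The silyl ether is the face-directing group for step 13 and the most labile of the later silyl groups.

Step 13
Reactants: 16 diene triethylsilyl ether
Product: 17 endoperoxide (O–O bridging C5 and C8 on the α face, C6=C7 retained, C10–OSiEt3 β)
Conditions: O2, tetraphenylporphyrin (1 mol %), visible light (LED), CH2Cl2, −78 °C; cold solution used directly in step 14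
Reagents that add atoms: oxygen, O=O
Why: Energy transfer from the excited porphyrin gives singlet oxygen, which adds to the ring-locked s-cis diene C5=C6–C7=C8 in a concerted suprafacial (4+2) cycloaddition, the oxygen counterpart of the Diels–Alder reaction and the standard entry from cyclopentadienes to 2,3-dioxabicyclo[2.2.1]hept-5-enes. The peroxide ring (C5–O–O–C8–C9, a 1,2-dioxolane) is closed by the cycloaddition itself and not by a separate cyclisation, both C–O bonds forming on one face. C5 and C8 are therefore set together and cis; their absolute sense is controlled by C10, whose silyloxy group should sit pseudo-axial on the β face (anti to the axial C11 methyl, with the C2 methyl equatorial), so that oxygen approaches from the α face. Lone-pair repulsion between the electrophilic oxygen and the allylic silyloxy oxygen works in the same direction. The step needs facial selectivity and periselectivity for cycloaddition over the ene reaction at the C4 and C10 hydrogens; the fixed s-cis geometry makes the cycloaddition far faster, and the quaternary C9 rules out 1,5-hydrogen shifts of the diene. The benzyl ether is inert to singlet oxygen. The strained peroxide can rearrange thermally or by Kornblum–DeLaMare fragmentation at C8–H, hence the low temperature, the absence of base and the direct transfer to step 14.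

Step 14
Reactants: 17 endoperoxide
Product: 18 enediol (C5–OH and C8–OH both α and cis, C6=C7, C10–OSiEt3 β, C13–OBn)
Conditions: thiourea (1.5 equiv), MeOH added to the cold solution, −78 °C → rt
Reagents that add atoms: none
Why: Thiourea cleaves the O–O bond by attack of sulfur on oxygen (endoperoxide reduction). Neither C–O bond is touched, so the cis relation of C5 and C8 is kept.

Step 15
Reactants: 18 enediol
Product: 19 C8 tert-butyldimethylsilyl ether of 18
Conditions: tBuMe2SiOTf (1.2 equiv), 2,6-lutidine, CH2Cl2, −78 °C
Reagents that add atoms: tert-butyldimethylsilyl trifluoromethanesulfonate, CC(C)(C)[Si](C)(C)OS(=O)(=O)C(F)(F)F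
Why: Selective silylation of the secondary allylic C8 hydroxyl; the tertiary C5 hydroxyl lies between two fully substituted carbons and should react far more slowly at −78 °C.

Step 16
Reactants: 19 bis(silyl ether)
Product: 20 C10 alcohol (C10–OH β, C8–OSitBuMe2 α, C5–OH α, C6=C7)
Conditions: HF·pyridine, pyridine, THF, 0 °C
Reagents that add atoms: none
Why: Selective desilylation: the triethylsilyl ether is cleaved much faster than the tert-butyldimethylsilyl ether, and the pyridine buffer keeps the allylic carbinols from ionising.

Step 17
Reactants: 20 C10 alcohol
Product: 21 enone (C10 ketone conjugated with C6=C7; C5–OH α, C8–OSitBuMe2 α, C13–OBn)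
Conditions: Dess–Martin periodinane, NaHCO3, CH2Cl2, 0 °C → rt
Reagents that add atoms: none
Why: Dess–Martin oxidation of the allylic secondary alcohol. The tertiary C5 hydroxyl cannot be oxidised and C8 is protected, so only C10 reacts; the neutral conditions spare the β-hydroxy enone.

Step 18
Reactants: 21 enone
Product: 22 saturated trans-fused hydroxy ketone (C6–H β, C5–OH α, C8–OSitBuMe2 α, C10=O, C13–OH)
Conditions: H2 (1 atm), 10% Pd/C, EtOAc–EtOH, rt
Reagents that add atoms: none
Why: Heterogeneous hydrogenation should add both hydrogens to the β face of C6=C7, opposite the C8 silyloxy and C5 hydroxyl groups, which gives the C6–H β, trans-fused ketone; the same conditions hydrogenolyse the benzyl ether. The trans-fused ketone is also expected to be the more stable C6 epimer, so later enolisation should not erode it.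

Step 19
Reactants: 22 hydroxy ketone
Product: 23 primary iodide (as 22 with C13–I)
Conditions: PPh3, I2, imidazole, CH2Cl2, 0 °C
Reagents that add atoms: iodine, II
Why: Appel iodination of the only primary alcohol; the tertiary C5 hydroxyl cannot be displaced, and the near-neutral medium leaves the β-hydroxy ketone intact.

Step 20
Reactants: 23 primary iodide; 24 4-bromofuran-2(5H)-one
Product: 26 C8 tert-butyldimethylsilyl ether of the target, via alkylzinc iodide 25 (not isolated)
Conditions: Zn dust (activated with BrCH2CH2Br and Me3SiCl), LiCl, THF, 30 °C; then 24, Pd2(dba)3 (2.5 mol %), SPhos (10 mol %), THF, rt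
Reagents that add atoms: none
Why: Negishi coupling: zinc inserts into the primary C–I bond, zerovalent palladium adds oxidatively to the activated vinylic C–Br bond of 24, and transmetalation with reductive elimination forms the C13–C(sp2) bond. Alkylzinc halides tolerate ketones and lactones, and the neutral conditions spare the β-hydroxy ketone.

Step 21
Reactants: 26 silyl ether of the target
Product: 27 (2R,3aS,5S,6R,8aS)-2,8a-dihydroxy-1,1,5,6-tetramethyl-5-[2-(5-oxo-2,5-dihydrofuran-3-yl)ethyl]octahydroazulen-4(1H)-one (the target)
Conditions: HF·pyridine, THF, 0 °C → rt
Reagents that add atoms: none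
Why: Fluoride-assisted, mildly acidic desilylation; basic fluoride sources are avoided because the butenolide and the β-hydroxy ketone are base-sensitive.

## Compound list

1 | methyl hydrogen (R)-3-methylglutarate | C[C@@H](CC(=O)OC)CC(=O)O | starting material
2 | methyl (R)-5-hydroxy-3-methylpentanoate | C[C@@H](CC(=O)OC)CCO | intermediate
3 | (R)-4-methyltetrahydro-2H-pyran-2-one | C[C@@H]1CCOC(=O)C1 | intermediate
4 | (3S,4R)-3,4-dimethyltetrahydro-2H-pyran-2-one | C[C@@H]1CCOC(=O)[C@H]1C | intermediate
5 | 2-(benzyloxy)ethanol | OCCOCc1ccccc1 | starting material
6 | 2-(benzyloxy)ethyl trifluoromethanesulfonate | O=S(=O)(OCCOCc1ccccc1)C(F)(F)F | intermediate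
7 | (3S,4R)-3-[2-(benzyloxy)ethyl]-3,4-dimethyltetrahydro-2H-pyran-2-one | C[C@@H]1CCOC(=O)[C@@]1(C)CCOCc1ccccc1 | intermediate
8 | (3S,4R)-3-[2-(benzyloxy)ethyl]-3,4-dimethyltetrahydro-2H-pyran-2-ol (both anomers) | C[C@@H]1CCOC(O)[C@@]1(C)CCOCc1ccccc1 | intermediate
9 | (E)-oxime of (2S,3R)-2-[2-(benzyloxy)ethyl]-5-hydroxy-2,3-dimethylpentanal | C[C@@H]([C@@](C)(/C=N/O)CCOCc1ccccc1)CCO | intermediate
10 | (2S,3R)-2-[2-(benzyloxy)ethyl]-5-iodo-2,3-dimethylpentanenitrile | C[C@@H]([C@@](C)(C#N)CCOCc1ccccc1)CCI | intermediate
11 | 4,4-dimethylcyclopent-2-en-1-one | CC1(C)CC(=O)C=C1 | starting material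
12 | (2S,3R)-2-[2-(benzyloxy)ethyl]-5-(5,5-dimethyl-2-oxocyclopent-3-en-1-yl)-2,3-dimethylpentanenitrile (both ring epimers) | C[C@@H]([C@@](C)(C#N)CCOCc1ccccc1)CCC1C(=O)C=CC1(C)C | intermediate
13 | 2-[(3R,4S)-6-(benzyloxy)-4-cyano-3,4-dimethylhexyl]-3,3-dimethylcyclopenta-1,4-dien-1-yl trifluoromethanesulfonate | C[C@@H]([C@@](C)(C#N)CCOCc1ccccc1)CCC1=C(OS(=O)(=O)C(F)(F)F)C=CC1(C)C | intermediate
14 | 2-[(3R,4S)-6-(benzyloxy)-4-formyl-3,4-dimethylhexyl]-3,3-dimethylcyclopenta-1,4-dien-1-yl trifluoromethanesulfonate | C[C@@H]([C@@](C)(C=O)CCOCc1ccccc1)CCC1=C(OS(=O)(=O)C(F)(F)F)C=CC1(C)C | intermediate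
15 | (4S,5S,6R)-5-[2-(benzyloxy)ethyl]-1,1,5,6-tetramethyl-1,4,5,6,7,8-hexahydroazulen-4-ol | C[C@@H]1CCC2=C(C=CC2(C)C)[C@@H](O)[C@@]1(C)CCOCc1ccccc1 | intermediate
16 | triethylsilyl ether of 15 (key-step precursor) | C[C@@H]1CCC2=C(C=CC2(C)C)[C@@H](O[Si](CC)(CC)CC)[C@@]1(C)CCOCc1ccccc1 | intermediate
17 | endoperoxide bridging C5 and C8 on the α face (key-step product) | C[C@@H]1CC[C@]23OO[C@H](C=C2[C@@H](O[Si](CC)(CC)CC)[C@@]1(C)CCOCc1ccccc1)C3(C)C | intermediate
18 | enediol: C5–OH and C8–OH α, C6=C7, C10–OSiEt3 β | C[C@@H]1CC[C@]2(O)C(=C[C@@H](O)C2(C)C)[C@@H](O[Si](CC)(CC)CC)[C@@]1(C)CCOCc1ccccc1 | intermediate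
19 | C8 tert-butyldimethylsilyl ether of 18 | C[C@@H]1CC[C@]2(O)C(=C[C@@H](O[Si](C)(C)C(C)(C)C)C2(C)C)[C@@H](O[Si](CC)(CC)CC)[C@@]1(C)CCOCc1ccccc1 | intermediate
20 | C10 alcohol (19 without the triethylsilyl group) | C[C@@H]1CC[C@]2(O)C(=C[C@@H](O[Si](C)(C)C(C)(C)C)C2(C)C)[C@@H](O)[C@@]1(C)CCOCc1ccccc1 | intermediate
21 | enone: C10 ketone conjugated with C6=C7 | C[C@@H]1CC[C@]2(O)C(=C[C@@H](O[Si](C)(C)C(C)(C)C)C2(C)C)C(=O)[C@@]1(C)CCOCc1ccccc1 | intermediate
22 | trans-fused hydroxy ketone: C6–H β, C13–OH | C[C@@H]1CC[C@]2(O)[C@H](C[C@@H](O[Si](C)(C)C(C)(C)C)C2(C)C)C(=O)[C@@]1(C)CCO | intermediate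
23 | primary iodide (22 with C13–I) | C[C@@H]1CC[C@]2(O)[C@H](C[C@@H](O[Si](C)(C)C(C)(C)C)C2(C)C)C(=O)[C@@]1(C)CCI | intermediate
24 | 4-bromofuran-2(5H)-one | O=C1C=C(Br)CO1 | starting material
25 | alkylzinc iodide (23 with C13–ZnI) | C[C@@H]1CC[C@]2(O)[C@H](C[C@@H](O[Si](C)(C)C(C)(C)C)C2(C)C)C(=O)[C@@]1(C)CC[Zn]I | intermediate
26 | C8 tert-butyldimethylsilyl ether of the target | C[C@@H]1CC[C@]2(O)[C@H](C[C@@H](O[Si](C)(C)C(C)(C)C)C2(C)C)C(=O)[C@@]1(C)CCC1=CC(=O)OC1 | intermediate
27 | (2R,3aS,5S,6R,8aS)-2,8a-dihydroxy-1,1,5,6-tetramethyl-5-[2-(5-oxo-2,5-dihydrofuran-3-yl)ethyl]octahydroazulen-4(1H)-one | C[C@@H]1CC[C@]2(O)[C@H](C[C@@H](O)C2(C)C)C(=O)[C@@]1(C)CCC1=CC(=O)OC1 | target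

## Step count and least certain steps

Total: 21 steps. Longest linear sequence: 20 steps (steps 1, 2 and 4 to 21); step 3 is a one-step side branch.

**Step 13 (key step).** The most likely failures are insufficient discrimination between the two diene faces, if the C10 silyloxy group does not sit pseudo-axial, and thermal or base-induced rearrangement of the strained peroxide before it is reduced. The fallback replaces the cycloaddition by a stepwise 1,4-dioxygenation. It sets out from 16 and comes back at 18. Dimethyldioxirane in acetone–CH2Cl2 at −78 °C should epoxidise the tetrasubstituted, most electron-rich C5=C6 bond from the α face; being bulkier than singlet oxygen, it is more sensitive to the silyloxy group. This gives the vinyl epoxide F1. Pd(PPh3)4 with acetic acid in THF then opens F1 in the 1,4-sense with net retention: zerovalent palladium ionises the C6–O bond anti, and acetate attacks C8 anti to the metal. This gives the cis hydroxy acetate F2, and K2CO3 in MeOH removes the acetate to give 18.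

**Step 11.** The ring closure may give the wrong or a mixed configuration at C10, because the methyl group and the arm on C11 differ little in size; simple reduction of the C6–O bond without cyclisation is the other risk. The fallback sets C10 by reagent control. It sets out from 15 as formed together with its C10 epimer F3 and comes back at 15. The mixture is oxidised with MnO2 to the cross-conjugated dienone F4, and F4 is reduced with catecholborane under Corey–Bakshi–Shibata oxazaborolidine catalysis, choosing the catalyst enantiomer that delivers hydride to the α face.

**Step 18.** Hydrogen could be delivered from the α face if the C5 hydroxyl anchors the substrate to the metal, giving the cis-fused epimer, and an allylic C–O bond could be hydrogenolysed before the alkene is saturated. The fallback separates the two tasks. It sets out from 21 and comes back at 22. Conjugate reduction with [(Ph3P)CuH]6 in toluene adds hydride to C7, and protonation gives the saturated ketone benzyl ether F5. Brief treatment with DBU equilibrates C6 towards the trans-fused ketone if needed, and hydrogenolysis over Pd(OH)2/C then removes the benzyl group to give 22.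

**Step 8.** The enolate carbon is next to a quaternary centre and the iodide is unactivated, so slow alkylation with proton exchange and recovery of 10 is the likely failure. The fallback changes the nucleophile. It sets out from 11 and 10 and comes back at 12. Enone 11 is condensed with N,N-dimethylhydrazine to the hydrazone F6, and its lithium aza-enolate (LiN(iPr)2, THF, −78 °C) is alkylated with 10 to give F7. Mild hydrolysis with aqueous oxalic acid returns 12.

**Step 20.** Zinc insertion may be sluggish, or the alkylzinc may be protonated by the free C5 hydroxyl, giving the reduced C13–H compound. The fallback avoids a preformed organometallic. It sets out from 23 and 24 and comes back at 26. A nickel-catalysed reductive cross-electrophile coupling with NiBr2(MeOCH2CH2OMe), 4,4′-di-tert-butyl-2,2′-bipyridine and manganese powder in DMA couples the two halides directly; this fallback makes no new compound (F0).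

Further compounds
F1 | step 13 | vinyl epoxide: α-epoxide across C5–C6 of 16, C7=C8 retained | C[C@@H]1CC[C@]23O[C@]2(C=CC3(C)C)[C@@H](O[Si](CC)(CC)CC)[C@@]1(C)CCOCc1ccccc1
F2 | step 13 | cis hydroxy acetate: 18 with C8–OAc | C[C@@H]1CC[C@]2(O)C(=C[C@@H](OC(C)=O)C2(C)C)[C@@H](O[Si](CC)(CC)CC)[C@@]1(C)CCOCc1ccccc1
F3 | step 11 | C10 epimer of 15 (C10–OH α) | C[C@@H]1CCC2=C(C=CC2(C)C)[C@H](O)[C@@]1(C)CCOCc1ccccc1
F4 | step 11 | cross-conjugated dienone (15 with C10=O) | C[C@@H]1CCC2=C(C=CC2(C)C)C(=O)[C@@]1(C)CCOCc1ccccc1
F5 | step 18 | trans-fused saturated ketone benzyl ether (22 with C13–OBn) | C[C@@H]1CC[C@]2(O)[C@H](C[C@@H](O[Si](C)(C)C(C)(C)C)C2(C)C)C(=O)[C@@]1(C)CCOCc1ccccc1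
F6 | step 8 | N,N-dimethylhydrazone of 11 (C=N isomers) | CN(C)N=C1C=CC(C)(C)C1
F7 | step 8 | N,N-dimethylhydrazone of 12 (ring epimers, C=N isomers) | C[C@@H]([C@@](C)(C#N)CCOCc1ccccc1)CCC1C(=NN(C)C)C=CC1(C)C
F0 | step 20 | none | none
A1 | alternative 1 | tricyclic cyclopropanol | C[C@@H]1CC[C@]23[C@H](C[C@@H](O)C2(C)C)[C@@]3(O)[C@@]1(C)CCO[Si](C)(C)C(C)(C)C
A2 | alternative 1 | methyl ester with tethered cyclopentene C5=C6 | C[C@@H]([C@@](C)(C(=O)OC)CCO[Si](C)(C)C(C)(C)C)CCC1=CC[C@@H](O)C1(C)C
A3 | alternative 2 | trans-fused hydroazulenone with C5 silyl ether and C8 benzyl ether | C[C@@H]1CC[C@]2(O[Si](C)(C)C)[C@H](C[C@@H](OCc3ccccc3)C2(C)C)C(=O)[C@@]1(C)CCOCc1ccccc1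
A4 | alternative 2 | cyclohexane with C10 vinyl and silyloxy groups and C5 silyloxy group and dibenzyl acetal chain (vinyl cis to the chain) | C[C@@H]1CC[C@@](O[Si](C)(C)C)(C(C)(C)C(OCc2ccccc2)OCc2ccccc2)[C@@](O[Si](C)(C)C)(C=C)[C@@]1(C)CCOCc1ccccc1
A5 | alternative 3 | trans-fused hydroazulenone bis(silyl ether) | C[C@@H]1CC[C@]2(O)[C@H](C[C@@H](O[Si](C)(C)C(C)(C)C)C2(C)C)C(=O)[C@@]1(C)CCO[Si](C)(C)C(C)(C)C
A6 | alternative 3 | aldehyde with tethered cyclopentenol (C5–OH, C6=C7, C8–OSitBuMe2) | C[C@@H]([C@@](C)(C=O)CCO[Si](C)(C)C(C)(C)C)CC[C@]1(O)C=C[C@@H](O[Si](C)(C)C(C)(C)C)C1(C)C
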